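Retrosynthesis: the nine phenols and the acid are unmasked last (all as silicon groups); the three galloyl ester C(=O)–O bonds are cut to one protected galloyl chloride; the C3–O and C4–O bonds are cut to a C3=C4 alkene.
Enabling feature: in the carbocycle, C2 (vinylic CH) and C5 (O-bearing CH next to C6H2) are 1,4-related and C1=C2 is conjugated to the carboxyl, so rejoining O5 to C2 (retro-E1cB) gives a 7-oxabicyclo[2.2.1]hept-5-ene-2-carbonyl compound.
That bicycle is cut at C1–C2 and C5–C6 (retro-Diels–Alder) into furan (C2–C5 and O5) and an acrylimide (C1, C6 and the carboxyl carbon).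
Forward: the carbocycle closes first as the oxygen-bridged cycloadduct; the bridge is opened to the dienoate and O5 is acylated in the same flask; dihydroxylation, two more acylations and global desilylation follow. The protected galloyl chloride is made separately from gallic acid.
Stereochemistry: C5 is set by the ligand-controlled cycloaddition (it is a bridgehead of the adduct); C3 and C4 are set by osmylation anti to the C5 ester; the third stereocentre of the adduct is deliberately erased.

Key step: step 1

Assumptions: 3-acryloyl-1,3-oxazolidin-2-one, the (R,R)-t-Bu-box ligand and 2-(trimethylsilyl)ethanol are taken as commercial. The sense of induction of the Cu(II)–t-Bu-box catalyst with furan is taken to follow that established for cyclopentadiene with the same dienophile; if it proved opposite, the ligand antipode would be used. Target numbering: C1 carboxyl-bearing, C2 vinylic CH, C3–C5 oxygen-bearing, C6 CH2.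

Step 1
Reactants: 1 furan; 2 3-acryloyl-1,3-oxazolidin-2-one
Product: 3 3-[(1R,2R,4R)-7-oxabicyclo[2.2.1]hept-5-ene-2-carbonyl]-1,3-oxazolidin-2-one (endo adduct)
Conditions: [Cu((R,R)-t-Bu-box)](SbF6)2 (5 mol %, from CuCl2, AgSbF6 and 2,2'-isopropylidenebis[(4R)-4-tert-butyl-2-oxazoline]), furan (excess), CH2Cl2, −78 °C; filtration through silica at −78 °C; recrystallisation
Reagents that add atoms: none
Why: Furan adds as the diene to the s-cis acrylimide, held as a bidentate chelate in the square-planar cationic Cu(II)–bis(oxazoline) complex, in a concerted, asynchronous normal-electron-demand [4+2] cycloaddition that forms the target bonds C1–C2 and C5–C6. The closest known reaction type is the bis(oxazoline)copper(II)-catalysed enantioselective Diels–Alder reaction of furan with an N-acryloyl oxazolidinone. Two rings close in the one intermolecular cycloaddition, the six-membered carbocycle of the target and the temporary oxygen-bridged five-membered ring (oxygen spanning C2 and C5), both by suprafacial bond formation across the furan 2,5-positions. The three new stereocentres (both bridgeheads and the imide-bearing carbon) are controlled by the ligand: the tert-butyl groups of the (R,R)-ligand block the Cα Re face of the chelated dienophile, so furan should add to the Cα Si face through the endo transition state and give the (1R,2R,4R) adduct. The step needs both face and endo selectivity, because an exo adduct formed on the same dienophile face carries mirror-image bridgeheads and would end as the enantiomer of the target once the imide-bearing carbon is made planar in step 5. Low temperature keeps the reversible cycloaddition under kinetic control, and crystallisation of the imide is expected to remove the exo isomer and raise the enantiomeric purity.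

Step 2
Reactants: 3 endo adduct
Product: 4 2-(trimethylsilyl)ethyl (1R,2R,4R)-7-oxabicyclo[2.2.1]hept-5-ene-2-carboxylate
Conditions: Me3SiCH2CH2OH, n-BuLi, THF, −78 → −20 °C; AcOH quench
Reagents that add atoms: 2-(trimethylsilyl)ethanol, C[Si](C)(C)CCO
Why: Acyl transfer from an N-acyl oxazolidinone to a lithium alkoxide (the standard transesterification used to make benzyl esters) occurs at the exocyclic carbonyl below 0 °C, where the adduct does not undergo cycloreversion; no stereocentre is formed, and epimerisation at C2 would be harmless because that centre is made planar in step 5.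

Step 3
Reactants: 5 gallic acid
Product: 7 3,4,5-tris(tert-butyldimethylsilyloxy)benzoic acid, via persilylated silyl ester 6 (not isolated)
Conditions: TBSCl (4.5 equiv), imidazole, DMF, rt; then AcOH/THF/H2O, rt
Reagents that add atoms: tert-butyldimethylsilyl chloride, CC(C)(C)[Si](C)(C)Cl
Why: Exhaustive silylation of the three phenols and the acid, followed by selective hydrolysis of the much more labile silyl ester under mild aqueous acid, is a standard protection sequence that involves no stereocentre.

Step 4
Reactants: 7 3,4,5-tris(tert-butyldimethylsilyloxy)benzoic acid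
Product: 8 3,4,5-tris(tert-butyldimethylsilyloxy)benzoyl chloride
Conditions: (COCl)2, DMF (cat.), CH2Cl2, 0 °C → rt; evaporation, used crude
Reagents that add atoms: oxalyl chloride, ClC(=O)C(=O)Cl
Why: Vilsmeier-type activation with oxalyl chloride and catalytic DMF converts the acid into the acid chloride under conditions that aryl silyl ethers tolerate.

Step 5
Reactants: 4 2-(trimethylsilyl)ethyl (1R,2R,4R)-7-oxabicyclo[2.2.1]hept-5-ene-2-carboxylate; 8 3,4,5-tris(tert-butyldimethylsilyloxy)benzoyl chloride
Product: 11 2-(trimethylsilyl)ethyl (5R)-5-{[3,4,5-tris(tert-butyldimethylsilyloxy)benzoyl]oxy}cyclohexa-1,3-diene-1-carboxylate, via lithium ester enolate 9 (not isolated), via lithium cyclohexadienyl alkoxide 10 (not isolated)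
Conditions: LiHMDS (1.05 equiv), THF, −78 → 0 °C; then 8 (1.1 equiv), −78 → 0 °C; rapid filtration through Et3N-deactivated silica
Reagents that add atoms: none
Why: Deprotonation α to the ester gives enolate 9, which expels the bridging oxygen in a strain-releasing E1cB β-elimination (the established base-induced opening of 7-oxanorbornene-2-carboxylates) to give alkoxide 10 with the C1=C2 enoate in place, and this lithium alkoxide is O-acylated by 8 before it can aromatise; the bridgehead that becomes C5 is not touched, so its configuration is retained.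

Step 6
Reactants: 11 5-O-aroyl dienoate
Product: 12 2-(trimethylsilyl)ethyl 5-O-[3,4,5-tris(tert-butyldimethylsilyloxy)benzoyl]shikimate (3,4-diol)
Conditions: OsO4 (2 mol %), NMO (1.3 equiv), acetone/H2O, 0 °C → rt
Reagents that add atoms: osmium tetroxide (catalytic oxygen carrier), O=[Os](=O)(=O)=O; N-methylmorpholine N-oxide, C[N+]1([O-])CCOCC1; water, O
Why: Catalytic OsO4/NMO cis-dihydroxylation takes place at the electron-richer, disubstituted C3=C4 bond rather than the ester-conjugated C1=C2 bond and, by the empirical anti rule for osmylation next to an allylic oxygen substituent, on the face opposite the bulky C5 aroyloxy group, which sets C3 and C4 cis to each other and trans to O5; an acyl shift among the oxygens would be of no consequence because all three carry the same acyl group after step 7.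

Step 7
Reactants: 12 3,4-diol; 8 3,4,5-tris(tert-butyldimethylsilyloxy)benzoyl chloride
Product: 13 2-(trimethylsilyl)ethyl 3,4,5-tris-O-[3,4,5-tris(tert-butyldimethylsilyloxy)benzoyl]shikimate
Conditions: 8 (2.6 equiv), pyridine, DMAP (cat.), CH2Cl2, 0 °C → rt
Reagents that add atoms: none
Why: DMAP-catalysed esterification of both secondary alcohols with the acid chloride is a routine acylation that touches no stereocentre, and pyridine is mild enough not to trigger β-elimination of the acylated shikimate.

Step 8
Reactants: 13 fully protected triester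
Product: 14 3,4,5-tri-O-galloylshikimic acid (target)
Conditions: TBAF (12 equiv), THF, 0 °C → rt, Ar, degassed; 1 M HCl work-up; Sephadex LH-20
Reagents that add atoms: none
Why: Fluoride-induced global desilylation cleaves the nine aryl O–Si bonds and fragments the 2-(trimethylsilyl)ethyl ester (loss of ethene and fluorotrimethylsilane) without the reducing conditions that would endanger the C1=C2 bond and the allylic C3 ester; acidic work-up returns the free phenols and the acid, and no stereocentre is affected.

Compound list
1 | furan | c1ccoc1 | starting material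
2 | 3-acryloyl-1,3-oxazolidin-2-one | C=CC(=O)N1CCOC1=O | starting material
3 | 3-[(1R,2R,4R)-7-oxabicyclo[2.2.1]hept-5-ene-2-carbonyl]-1,3-oxazolidin-2-one (endo) | O=C([C@@H]1C[C@@H]2C=C[C@H]1O2)N1CCOC1=O | intermediate
4 | 2-(trimethylsilyl)ethyl (1R,2R,4R)-7-oxabicyclo[2.2.1]hept-5-ene-2-carboxylate | C[Si](C)(C)CCOC(=O)[C@@H]1C[C@@H]2C=C[C@H]1O2 | intermediate
5 | gallic acid | OC(=O)c1cc(O)c(O)c(O)c1 | starting material
6 | tert-butyldimethylsilyl 3,4,5-tris(tert-butyldimethylsilyloxy)benzoate | CC(C)(C)[Si](C)(C)OC(=O)c1cc(O[Si](C)(C)C(C)(C)C)c(O[Si](C)(C)C(C)(C)C)c(O[Si](C)(C)C(C)(C)C)c1 | intermediate (not isolated)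
7 | 3,4,5-tris(tert-butyldimethylsilyloxy)benzoic acid | OC(=O)c1cc(O[Si](C)(C)C(C)(C)C)c(O[Si](C)(C)C(C)(C)C)c(O[Si](C)(C)C(C)(C)C)c1 | intermediate
8 | 3,4,5-tris(tert-butyldimethylsilyloxy)benzoyl chloride | ClC(=O)c1cc(O[Si](C)(C)C(C)(C)C)c(O[Si](C)(C)C(C)(C)C)c(O[Si](C)(C)C(C)(C)C)c1 | intermediate
9 | lithium 1-[2-(trimethylsilyl)ethoxy]-1-[(1R,4R)-7-oxabicyclo[2.2.1]hept-5-en-2-ylidene]methanolate (ester enolate of 4) | [Li+].[O-]C(OCC[Si](C)(C)C)=C1C[C@@H]2C=C[C@H]1O2 | intermediate (not isolated)
10 | lithium (1R)-5-{[2-(trimethylsilyl)ethoxy]carbonyl}cyclohexa-2,4-dien-1-olate | C[Si](C)(C)CCOC(=O)C1=CC=C[C@H]([O-])C1.[Li+] | intermediate (not isolated)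
11 | 2-(trimethylsilyl)ethyl (5R)-5-{[3,4,5-tris(tert-butyldimethylsilyloxy)benzoyl]oxy}cyclohexa-1,3-diene-1-carboxylate | C[Si](C)(C)CCOC(=O)C1=CC=C[C@H](OC(=O)c2cc(O[Si](C)(C)C(C)(C)C)c(O[Si](C)(C)C(C)(C)C)c(O[Si](C)(C)C(C)(C)C)c2)C1 | intermediate
12 | 2-(trimethylsilyl)ethyl 5-O-[3,4,5-tris(tert-butyldimethylsilyloxy)benzoyl]shikimate | C[Si](C)(C)CCOC(=O)C1=C[C@@H](O)[C@@H](O)[C@H](OC(=O)c2cc(O[Si](C)(C)C(C)(C)C)c(O[Si](C)(C)C(C)(C)C)c(O[Si](C)(C)C(C)(C)C)c2)C1 | intermediate
13 | 2-(trimethylsilyl)ethyl 3,4,5-tris-O-[3,4,5-tris(tert-butyldimethylsilyloxy)benzoyl]shikimate | C[Si](C)(C)CCOC(=O)C1=C[C@@H](OC(=O)c2cc(O[Si](C)(C)C(C)(C)C)c(O[Si](C)(C)C(C)(C)C)c(O[Si](C)(C)C(C)(C)C)c2)[C@@H](OC(=O)c2cc(O[Si](C)(C)C(C)(C)C)c(O[Si](C)(C)C(C)(C)C)c(O[Si](C)(C)C(C)(C)C)c2)[C@H](OC(=O)c2cc(O[Si](C)(C)C(C)(C)C)c(O[Si](C)(C)C(C)(C)C)c(O[Si](C)(C)C(C)(C)C)c2)C1 | intermediate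
14 | 3,4,5-tri-O-galloylshikimic acid | O=C(O)C1=C[C@@H](OC(=O)c2cc(O)c(O)c(O)c2)[C@@H](OC(=O)c2cc(O)c(O)c(O)c2)[C@H](OC(=O)c2cc(O)c(O)c(O)c2)C1 | target

Total step count: 8. Longest linear sequence: 6 steps (1, 2, 5, 6, 7, 8); the two-step branch (3, 4) converges at step 5 and supplies step 7 as well.

Steps most likely to fail

Step 8. Under unbuffered fluoride the phenoxides and fluoride may deprotonate the enoate ester at C3 and start loss of a galloate with aromatisation, or the polyphenolates may be oxidised, before the slower fragmentation of the silylethyl ester is complete. The fallback sets out from 13 and separates the two events. Trifluoroacetic acid in CH2Cl2 should cleave the 2-(trimethylsilyl)ethyl ester while the aryl silyl ethers survive, giving 3,4,5-tris-O-[3,4,5-tris(tert-butyldimethylsilyloxy)benzoyl]shikimic acid F1. Buffered, near-neutral fluoride (Et3N·3HF in THF) then removes the nine silyl groups from the carboxylic acid, which is not prone to the elimination, and the route is rejoined at 14.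

Step 5. Alkoxide 10 may aromatise by loss of the C5 oxygen function if acylation by the hindered aroyl chloride is slow, or a silyl group may be transferred from 8 to the alkoxide instead of the acyl group. The fallback sets out from 4 and postpones all galloylation. The same LiHMDS opening is quenched with chlorotriethylsilane to give 2-(trimethylsilyl)ethyl (5R)-5-(triethylsilyloxy)cyclohexa-1,3-diene-1-carboxylate F2. Catalytic OsO4/NMO anti to the silyloxy group gives 2-(trimethylsilyl)ethyl 5-O-(triethylsilyl)shikimate F3. HF·pyridine removes the triethylsilyl group to give 2-(trimethylsilyl)ethyl shikimate F4. Exhaustive acylation of this triol with three equivalents of 8 (pyridine, DMAP) rejoins the route at 13.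

Step 1. Endo or face selectivity may be incomplete, or Lewis-acid-promoted cycloreversion during isolation may erode the isomeric purity. The fallback sets out from 1 and replaces catalyst control by classical resolution. Furan and acrylic acid, combined without a chiral catalyst, should give after crystallisation racemic endo-7-oxabicyclo[2.2.1]hept-5-ene-2-carboxylic acid F5. Crystallisation of its salt with one enantiomer of 1-phenylethylamine and acidification gives (1R,2R,4R)-7-oxabicyclo[2.2.1]hept-5-ene-2-carboxylic acid F6. Steglich esterification with 2-(trimethylsilyl)ethanol (DCC, DMAP) rejoins the route at 4.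

Further compounds
F1 | step 8 | 3,4,5-tris-O-[3,4,5-tris(tert-butyldimethylsilyloxy)benzoyl]shikimic acid | OC(=O)C1=C[C@@H](OC(=O)c2cc(O[Si](C)(C)C(C)(C)C)c(O[Si](C)(C)C(C)(C)C)c(O[Si](C)(C)C(C)(C)C)c2)[C@@H](OC(=O)c2cc(O[Si](C)(C)C(C)(C)C)c(O[Si](C)(C)C(C)(C)C)c(O[Si](C)(C)C(C)(C)C)c2)[C@H](OC(=O)c2cc(O[Si](C)(C)C(C)(C)C)c(O[Si](C)(C)C(C)(C)C)c(O[Si](C)(C)C(C)(C)C)c2)C1
F2 | step 5 | 2-(trimethylsilyl)ethyl (5R)-5-(triethylsilyloxy)cyclohexa-1,3-diene-1-carboxylate | C[Si](C)(C)CCOC(=O)C1=CC=C[C@H](O[Si](CC)(CC)CC)C1
F3 | step 5 | 2-(trimethylsilyl)ethyl 5-O-(triethylsilyl)shikimate | C[Si](C)(C)CCOC(=O)C1=C[C@@H](O)[C@@H](O)[C@H](O[Si](CC)(CC)CC)C1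
F4 | step 5 | 2-(trimethylsilyl)ethyl shikimate | C[Si](C)(C)CCOC(=O)C1=C[C@@H](O)[C@@H](O)[C@H](O)C1
F5 | step 1 | racemic endo-7-oxabicyclo[2.2.1]hept-5-ene-2-carboxylic acid (relative configuration 1R*,2R*,4R*; racemate, so no absolute descriptors) | OC(=O)C1CC2C=CC1O2
F6 | step 1 | (1R,2R,4R)-7-oxabicyclo[2.2.1]hept-5-ene-2-carboxylic acid | OC(=O)[C@@H]1C[C@@H]2C=C[C@H]1O2
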